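**Retrosynthetic overview**

- Feature: ring A (C4a, C5, C6, C7, C8, C8a) carries OMe on C6, OH on C7 and H on C5 and C8. C4a, C5, C6, C7 and both oxygens are carried as a 4-methoxyfuran bonded through its C2 (the future C4a) to C4, and C8a/C8 come from a terminal alkyne on C1.
- Key disconnection: bonds C4a–C8a and C7–C8 (furan/alkyne [4+2], then opening of the oxygen bridge), which closes rings B and A together from an open-chain furyl keto ester that already holds C1 and C2.
- The precursor comes from a copper-catalysed asymmetric propargylic substitution (bond C1–C2, both stereocentres) between a racemic ring C propargylic acetate and an α-silyloxy β-keto ester. The keto ester already contains the furylmethyl ketone, made from (4-methoxyfuran-2-yl)acetic acid and a glycolate enolate, because attaching the furan later to a methyl ketone enolate would need a basic addition that a furanone partner answers by deprotonation.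
- After the key step, the C3 ketone becomes C3(OH)(CH2OH) through a one-carbon silicon tether on the C2 oxygen (radical 5-exo closure on the C3=C4 silyl enol ether, Tamao–Fleming oxidation); then saponification and hydrogenolysis.
- Ring order: ring C is bought (5-hydroxyvanillin); rings B and A form together in the key step.

Key step: step 9

Assumption: the (S,S)-Ph-pybox ligand is taken to favour the (1R,2S) isomer 15; if the first runs show the opposite sense at C1, the (R,R) ligand is used with nothing else changed.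
Abbreviation: Ar = 3,4-bis(benzyloxy)-5-methoxyphenyl.

**Route**

Step 1
Reactants: 1 5-hydroxyvanillin (3,4-dihydroxy-5-methoxybenzaldehyde)
Product: 2 3,4-bis(benzyloxy)-5-methoxybenzaldehyde
Conditions: BnBr (2.4 equiv), K2CO3, DMF, 60 °C
Reagents that add atoms: benzyl bromide, BrCc1ccccc1
Why: Williamson ether synthesis on both phenols should be clean because the aldehyde has no α-hydrogen and the phenoxides are the only nucleophiles.

Step 2
Reactants: 2 3,4-bis(benzyloxy)-5-methoxybenzaldehyde; 3 ethynylmagnesium bromide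
Product: 4 racemic 1-Ar-prop-2-yn-1-ol
Conditions: THF, 0 °C; sat. aq NH4Cl
Reagents that add atoms: none
Why: Grignard addition of the acetylide to a non-enolisable aldehyde; the carbinol is left racemic on purpose because step 8 is enantioconvergent.

Step 3
Reactants: 4 racemic 1-Ar-prop-2-yn-1-ol
Product: 5 racemic 1-Ar-prop-2-yn-1-yl acetate
Conditions: Ac2O, Et3N, DMAP (cat.), CH2Cl2, 0 °C
Reagents that add atoms: acetic anhydride, CC(=O)OC(C)=O
Why: DMAP-catalysed acylation of a secondary alcohol under basic conditions, which avoids ionising the electron-rich propargylic position.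

Step 4
Reactants: 6 4-bromo-2-furaldehyde
Product: 7 racemic 1-(4-bromofuran-2-yl)-2,2,2-trichloroethan-1-ol
Conditions: CHCl3, DBU (1 equiv), 0 °C → rt
Reagents that add atoms: chloroform, ClC(Cl)Cl
Why: Amidine-promoted addition of the trichloromethyl anion to a non-enolisable aromatic aldehyde; the new carbinol centre is racemic and disappears in step 5.

Step 5
Reactants: 7 racemic 1-(4-bromofuran-2-yl)-2,2,2-trichloroethan-1-ol
Product: 10 (4-bromofuran-2-yl)acetic acid, via dichloro-oxirane 8 (not isolated), via acyl chloride 9 (not isolated)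
Conditions: NaBH4, NaOH, t-BuOH/H2O, 55 °C; citric acid to pH 4
Reagents that add atoms: sodium hydroxide, [Na+].[OH-]
Why: Jocic-type reductive one-carbon homologation, in which the alkoxide closes to the gem-dichloro-epoxide, hydride opens it at the furfuryl carbon and the acyl chloride so formed is hydrolysed by hydroxide.

Step 6
Reactants: 10 (4-bromofuran-2-yl)acetic acid
Product: 11 (4-methoxyfuran-2-yl)acetic acid
Conditions: NaOMe (5 equiv), CuBr (10 mol %), MeOH/DMF, 100 °C; cold citrate buffer, pH 4.5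
Reagents that add atoms: sodium methoxide, [Na+].[O-]C
Why: Ullmann-type copper-catalysed methoxylation of the heteroaryl bromide, run on the carboxylate salt so that no base-sensitive group is present and the acid-labile methoxyfuran appears only after the last acidic operation of this branch.

Step 7
Reactants: 11 (4-methoxyfuran-2-yl)acetic acid; 12 methyl 2-[(tert-butyldimethylsilyl)oxy]acetate
Product: 14 methyl 2-[(tert-butyldimethylsilyl)oxy]-4-(4-methoxyfuran-2-yl)-3-oxobutanoate, via acyl imidazole 13 (not isolated)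
Conditions: 11, CDI, THF, rt; added to 12 (2.2 equiv), LiN(iPr)2, THF, −78 °C; AcOH quench
Reagents that add atoms: none
Why: Crossed Claisen condensation of a glycolate ester enolate with an acyl imidazole, the second equivalent of enolate taking up the acidic product; C2 of 14 is racemic and is enolised again in step 8.

Step 8
Reactants: 5 racemic 1-Ar-prop-2-yn-1-yl acetate; 14 methyl 2-[(tert-butyldimethylsilyl)oxy]-4-(4-methoxyfuran-2-yl)-3-oxobutanoate
Product: 15 methyl (2S)-2-[(1R)-1-Ar-prop-2-yn-1-yl]-2-[(tert-butyldimethylsilyl)oxy]-4-(4-methoxyfuran-2-yl)-3-oxobutanoate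
Conditions: CuOTf·0.5C6H6 (5 mol %), (S,S)-Ph-pybox (10 mol %), iPr2NEt (1.2 equiv), MeOH, −20 °C
Reagents that add atoms: none
Why: Copper-catalysed asymmetric propargylic substitution, in which the copper acetylide of 5 ionises to a copper allenylidene that the chelated enolate of 14 attacks at the γ-carbon; both enantiomers of 5 converge on the C1 configuration fixed by the pybox ligand, and the fixed geometry of the chelated, fully substituted enolate in the ligand pocket should set C2, as with other 2-substituted β-keto esters.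

Step 9
Reactants: 15 methyl (2S)-2-[(1R)-1-Ar-prop-2-yn-1-yl]-2-[(tert-butyldimethylsilyl)oxy]-4-(4-methoxyfuran-2-yl)-3-oxobutanoate
Product: 17 methyl (1S,2S)-1-Ar-2-[(tert-butyldimethylsilyl)oxy]-7-hydroxy-6-methoxy-3-oxo-1,2,3,4-tetrahydronaphthalene-2-carboxylate, via oxanorbornadiene cycloadduct 16 (not isolated)
Conditions: 1,2-dichlorobenzene (0.01 M), BHT (cat.), 160 °C, sealed tube
Reagents that add atoms: none
Why: On heating, positions 2 and 5 of the electron-rich 4-methoxyfuran add across the tethered terminal alkyne to give oxanorbornadiene 16, whose C4a–O bond then ionises (the C4a cation is an oxocarbenium ion through C5=C6–OMe) and loss of the C7 proton gives the phenol. The closest known reaction type is the intramolecular Diels–Alder reaction of furans with tethered alkynes followed by opening of the oxygen bridge to a phenol. Ring B closes in the cycloaddition as the six-membered ring that holds the four-atom tether C4–C3–C2–C1 (bond C4a–C8a), and ring A closes through the second new bond C7–C8 and becomes benzenoid when the bridge opens. No lasting stereocentre is formed: the bridgeheads C4a and C7 of 16 end as sp2 carbons, and C1 and C2 are untouched because C2 is quaternary and the C1 hydrogen is not α to a carbonyl. The step needs one orientation of addition and one sense of bridge opening: the tether allows only the C4a–C8a/C7–C8 pairing, and only C4a–O cleavage is assisted by the C6 methoxy group and leaves a hydrogen (on C7) to be lost, so the 6-methoxy-7-hydroxy pattern with hydrogens on C5 and C8 follows.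

Step 10
Reactants: 17 methyl (1S,2S)-1-Ar-2-[(tert-butyldimethylsilyl)oxy]-7-hydroxy-6-methoxy-3-oxo-1,2,3,4-tetrahydronaphthalene-2-carboxylate
Product: 18 methyl (1S,2S)-7-(benzyloxy)-1-Ar-2-[(tert-butyldimethylsilyl)oxy]-6-methoxy-3-oxo-1,2,3,4-tetrahydronaphthalene-2-carboxylate
Conditions: BnBr (1.1 equiv), K2CO3, acetone, 40 °C
Reagents that add atoms: benzyl bromide, BrCc1ccccc1
Why: Williamson ether synthesis at the phenol, which is far more acidic than the C4 methylene of the ketone, so O-benzylation should precede any C-alkylation.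

Step 11
Reactants: 18 methyl (1S,2S)-7-(benzyloxy)-1-Ar-2-[(tert-butyldimethylsilyl)oxy]-6-methoxy-3-oxo-1,2,3,4-tetrahydronaphthalene-2-carboxylate
Product: 19 methyl (1S,2S)-7-(benzyloxy)-1-Ar-2-hydroxy-6-methoxy-3-oxo-1,2,3,4-tetrahydronaphthalene-2-carboxylate
Conditions: HF·pyridine, THF/pyridine, 0 °C → rt
Reagents that add atoms: none
Why: Fluoride-mediated desilylation under buffered acidic conditions, chosen so that no free tertiary alkoxide next to the ketone forms (which could trigger retro-Claisen or α-ketol shift).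

Step 12
Reactants: 19 methyl (1S,2S)-7-(benzyloxy)-1-Ar-2-hydroxy-6-methoxy-3-oxo-1,2,3,4-tetrahydronaphthalene-2-carboxylate
Product: 20 methyl (1S,2S)-7-(benzyloxy)-1-Ar-2-{[(bromomethyl)dimethylsilyl]oxy}-6-methoxy-3-oxo-1,2,3,4-tetrahydronaphthalene-2-carboxylate
Conditions: BrCH2SiMe2Cl, Et3N, DMAP (cat.), CH2Cl2, 0 °C
Reagents that add atoms: (bromomethyl)chlorodimethylsilane, C[Si](C)(Cl)CBr
Why: Silylation of the tertiary alcohol with a small, reactive chlorosilane installs the one-carbon tether on the C2 oxygen.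

Step 13
Reactants: 20 methyl (1S,2S)-7-(benzyloxy)-1-Ar-2-{[(bromomethyl)dimethylsilyl]oxy}-6-methoxy-3-oxo-1,2,3,4-tetrahydronaphthalene-2-carboxylate
Product: 21 methyl (1S,2S)-7-(benzyloxy)-1-Ar-2-{[(bromomethyl)dimethylsilyl]oxy}-6-methoxy-3-[(trimethylsilyl)oxy]-1,2-dihydronaphthalene-2-carboxylate
Conditions: TMSOTf, Et3N, CH2Cl2, −20 → 0 °C; non-aqueous work-up
Reagents that add atoms: trimethylsilyl triflate, C[Si](C)(C)OS(=O)(=O)C(F)(F)F
Why: Silyl enol ether formation by soft enolisation, regiospecific because C2 is quaternary and the C3=C4 enol is conjugated with ring A.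

Step 14
Reactants: 21 methyl (1S,2S)-7-(benzyloxy)-1-Ar-2-{[(bromomethyl)dimethylsilyl]oxy}-6-methoxy-3-[(trimethylsilyl)oxy]-1,2-dihydronaphthalene-2-carboxylate
Product: 22 cis-fused oxasilolane (ring C2–O–SiMe2–CH2–C3; C3–OSiMe3; C4 is CH2; 1S,2S,3S in tetralin numbering)
Conditions: Bu3SnH (slow addition), AIBN (cat.), benzene (0.01 M), 80 °C
Reagents that add atoms: none
Why: Silicon-tethered 5-exo radical cyclisation (Nishiyama–Stork type): the α-silyl radical adds to C3 of the styrene-like enol ether to leave a benzylic C4 radical that is reduced by the stannane, and because the five-membered oxasilolane can only be cis-fused the new C3–CH2 bond is forced onto the face of the C2 oxygen.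

Step 15
Reactants: 22 cis-fused oxasilolane (C3–OSiMe3)
Product: 24 methyl (1S,2S,3R)-7-(benzyloxy)-1-Ar-2,3-dihydroxy-3-(hydroxymethyl)-6-methoxy-1,2,3,4-tetrahydronaphthalene-2-carboxylate, via hydroxy oxasilolane 23 (not isolated)
Conditions: KF, KHCO3, 30% H2O2, THF/MeOH, rt → 40 °C
Reagents that add atoms: hydrogen peroxide, OO
Why: Tamao–Fleming oxidation of the alkoxysilane converts C–Si into C–OH with retention and frees the C2 hydroxyl, the labile tertiary trimethylsilyl ether being cleaved first under the same fluoride/methanol conditions; the configuration at C3 is the one set in step 14.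

Step 16
Reactants: 24 methyl (1S,2S,3R)-7-(benzyloxy)-1-Ar-2,3-dihydroxy-3-(hydroxymethyl)-6-methoxy-1,2,3,4-tetrahydronaphthalene-2-carboxylate
Product: 25 (1S,2S,3R)-7-(benzyloxy)-1-Ar-2,3-dihydroxy-3-(hydroxymethyl)-6-methoxy-1,2,3,4-tetrahydronaphthalene-2-carboxylic acid
Conditions: LiOH, THF/H2O, rt; 1 M HCl to pH 3
Reagents that add atoms: lithium hydroxide, [Li+].[OH-]
Why: Saponification of an α-hydroxy methyl ester, done while all phenols are still benzylated so that no air-sensitive catechol meets base.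

Step 17
Reactants: 25 (1S,2S,3R)-7-(benzyloxy)-1-Ar-2,3-dihydroxy-3-(hydroxymethyl)-6-methoxy-1,2,3,4-tetrahydronaphthalene-2-carboxylic acid
Product: 26 plicatic acid
Conditions: H2 (1 atm), Pd/C, MeOH, rt
Reagents that add atoms: none
Why: Catalytic hydrogenolysis removes the three benzyl ethers under neutral conditions and leaves the three stereocentres, none of which carries a benzylic C–O bond, untouched.

**Compound list**

1 | 5-hydroxyvanillin | COc1cc(C=O)cc(O)c1O | starting material
2 | 3,4-bis(benzyloxy)-5-methoxybenzaldehyde | COc1cc(C=O)cc(OCc2ccccc2)c1OCc1ccccc1 | intermediate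
3 | ethynylmagnesium bromide | C#C[Mg]Br | starting material
4 | racemic 1-Ar-prop-2-yn-1-ol | C#CC(O)c1cc(OCc2ccccc2)c(OCc2ccccc2)c(OC)c1 | intermediate
5 | racemic 1-Ar-prop-2-yn-1-yl acetate | C#CC(OC(C)=O)c1cc(OCc2ccccc2)c(OCc2ccccc2)c(OC)c1 | intermediate
6 | 4-bromo-2-furaldehyde | O=Cc1cc(Br)co1 | starting material
7 | racemic 1-(4-bromofuran-2-yl)-2,2,2-trichloroethan-1-ol | OC(c1cc(Br)co1)C(Cl)(Cl)Cl | intermediate
8 | 3-(4-bromofuran-2-yl)-2,2-dichlorooxirane | ClC1(Cl)OC1c1cc(Br)co1 | intermediate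
9 | (4-bromofuran-2-yl)acetyl chloride | O=C(Cl)Cc1cc(Br)co1 | intermediate
10 | (4-bromofuran-2-yl)acetic acid | OC(=O)Cc1cc(Br)co1 | intermediate
11 | (4-methoxyfuran-2-yl)acetic acid | COc1coc(CC(=O)O)c1 | intermediate
12 | methyl 2-[(tert-butyldimethylsilyl)oxy]acetate | COC(=O)CO[Si](C)(C)C(C)(C)C | starting material
13 | 1-[(4-methoxyfuran-2-yl)acetyl]imidazole | COc1coc(CC(=O)n2ccnc2)c1 | intermediate
14 | methyl 2-[(tert-butyldimethylsilyl)oxy]-4-(4-methoxyfuran-2-yl)-3-oxobutanoate (racemic at C2) | COC(=O)C(O[Si](C)(C)C(C)(C)C)C(=O)Cc1cc(OC)co1 | intermediate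
15 | methyl (2S)-2-[(1R)-1-Ar-prop-2-yn-1-yl]-2-[(tert-butyldimethylsilyl)oxy]-4-(4-methoxyfuran-2-yl)-3-oxobutanoate | C#C[C@H](c1cc(OCc2ccccc2)c(OCc2ccccc2)c(OC)c1)[C@@](O[Si](C)(C)C(C)(C)C)(C(=O)OC)C(=O)Cc1cc(OC)co1 | intermediate
16 | oxanorbornadiene cycloadduct (oxygen bridge between C4a and C7; C1 and C2 as in 15; bridgehead configuration not defined) | COC1=CC23CC(=O)[C@](O[Si](C)(C)C(C)(C)C)(C(=O)OC)[C@@H](c4cc(OCc5ccccc5)c(OCc5ccccc5)c(OC)c4)C2=CC1O3 | intermediate
17 | methyl (1S,2S)-1-Ar-2-[(tert-butyldimethylsilyl)oxy]-7-hydroxy-6-methoxy-3-oxo-1,2,3,4-tetrahydronaphthalene-2-carboxylate | COc1cc2c(cc1O)[C@H](c1cc(OCc3ccccc3)c(OCc3ccccc3)c(OC)c1)[C@@](O[Si](C)(C)C(C)(C)C)(C(=O)OC)C(=O)C2 | intermediate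
18 | methyl (1S,2S)-7-(benzyloxy)-1-Ar-2-[(tert-butyldimethylsilyl)oxy]-6-methoxy-3-oxo-1,2,3,4-tetrahydronaphthalene-2-carboxylate | COc1cc2c(cc1OCc3ccccc3)[C@H](c3cc(OCc4ccccc4)c(OCc4ccccc4)c(OC)c3)[C@@](O[Si](C)(C)C(C)(C)C)(C(=O)OC)C(=O)C2 | intermediate
19 | methyl (1S,2S)-7-(benzyloxy)-1-Ar-2-hydroxy-6-methoxy-3-oxo-1,2,3,4-tetrahydronaphthalene-2-carboxylate | COc1cc2c(cc1OCc3ccccc3)[C@H](c3cc(OCc4ccccc4)c(OCc4ccccc4)c(OC)c3)[C@@](O)(C(=O)OC)C(=O)C2 | intermediate
20 | methyl (1S,2S)-7-(benzyloxy)-1-Ar-2-{[(bromomethyl)dimethylsilyl]oxy}-6-methoxy-3-oxo-1,2,3,4-tetrahydronaphthalene-2-carboxylate | COc1cc2c(cc1OCc3ccccc3)[C@H](c3cc(OCc4ccccc4)c(OCc4ccccc4)c(OC)c3)[C@@](O[Si](C)(C)CBr)(C(=O)OC)C(=O)C2 | intermediate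
21 | methyl (1S,2S)-7-(benzyloxy)-1-Ar-2-{[(bromomethyl)dimethylsilyl]oxy}-6-methoxy-3-[(trimethylsilyl)oxy]-1,2-dihydronaphthalene-2-carboxylate | COc1cc2c(cc1OCc3ccccc3)[C@H](c3cc(OCc4ccccc4)c(OCc4ccccc4)c(OC)c3)[C@@](O[Si](C)(C)CBr)(C(=O)OC)C(O[Si](C)(C)C)=C2 | intermediate
22 | cis-fused oxasilolane (ring C2–O–SiMe2–CH2–C3; C3–OSiMe3; 1S,2S,3S in tetralin numbering) | COc1cc2c(cc1OCc3ccccc3)[C@H](c3cc(OCc4ccccc4)c(OCc4ccccc4)c(OC)c3)[C@]1(C(=O)OC)O[Si](C)(C)C[C@]1(O[Si](C)(C)C)C2 | intermediate
23 | hydroxy oxasilolane (as 22 with free C3–OH) | COc1cc2c(cc1OCc3ccccc3)[C@H](c3cc(OCc4ccccc4)c(OCc4ccccc4)c(OC)c3)[C@]1(C(=O)OC)O[Si](C)(C)C[C@]1(O)C2 | intermediate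
24 | methyl (1S,2S,3R)-7-(benzyloxy)-1-Ar-2,3-dihydroxy-3-(hydroxymethyl)-6-methoxy-1,2,3,4-tetrahydronaphthalene-2-carboxylate | COc1cc2c(cc1OCc3ccccc3)[C@H](c3cc(OCc4ccccc4)c(OCc4ccccc4)c(OC)c3)[C@@](O)(C(=O)OC)[C@](O)(CO)C2 | intermediate
25 | (1S,2S,3R)-7-(benzyloxy)-1-Ar-2,3-dihydroxy-3-(hydroxymethyl)-6-methoxy-1,2,3,4-tetrahydronaphthalene-2-carboxylic acid | COc1cc2c(cc1OCc3ccccc3)[C@H](c3cc(OCc4ccccc4)c(OCc4ccccc4)c(OC)c3)[C@@](O)(C(=O)O)[C@](O)(CO)C2 | intermediate
26 | plicatic acid, (1S,2S,3R)-1-(3,4-dihydroxy-5-methoxyphenyl)-2,3,7-trihydroxy-3-(hydroxymethyl)-6-methoxy-1,2,3,4-tetrahydronaphthalene-2-carboxylic acid | COc1cc2c(cc1O)[C@H](c1cc(O)c(O)c(OC)c1)[C@@](O)(C(=O)O)[C@](O)(CO)C2 | target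

**Step count**

Total: 17 steps. Longest linear sequence: 14 steps (steps 4 to 17, from 4-bromo-2-furaldehyde).

**Steps most likely to fail, with fallbacks**

1. Step 9 (key step). At the temperature an unactivated terminal alkyne needs, the C3 ketone may enolise towards the furyl-bearing C4 and the enol may close onto the alkyne (Conia-ene) or the furfuryl ketone may degrade before the cycloaddition takes place. The fallback removes the ketone for the duration of the cycloaddition. It sets out from 15, which is reduced under Luche conditions (NaBH4, CeCl3·7H2O, MeOH, −40 °C) to the C3 carbinol of 15, methyl (2S)-2-[(1R)-1-Ar-prop-2-yn-1-yl]-2-[(tert-butyldimethylsilyl)oxy]-3-hydroxy-4-(4-methoxyfuran-2-yl)butanoate F1 (either C3 epimer serves). Heating F1 as in step 9 should give the 3-hydroxy analogue of 17, methyl (1S,2S)-1-Ar-2-[(tert-butyldimethylsilyl)oxy]-3,7-dihydroxy-6-methoxy-1,2,3,4-tetrahydronaphthalene-2-carboxylate F2. Benzylation of the phenol (BnBr, K2CO3, acetone) gives the 7-benzyl ether F3, and Dess–Martin oxidation of the secondary alcohol returns to the route at 18.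

2. Step 8. Facial discrimination at the fully substituted enolate carbon may be poor, so C2 would come out as a mixture, and the electron-rich furan C5 may compete as a nucleophile for the allenylidene. The fallback sets the two centres in separate steps. It sets out from 11 and 5: the acyl imidazole 13 made from 11 is condensed with potassium methyl malonate (MgCl2, Et3N, THF; Masamune–Brooks) to methyl 4-(4-methoxyfuran-2-yl)-3-oxobutanoate F4. The same copper–pybox catalyst joins F4 and 5, a nucleophile class with firm precedent, to methyl 2-[(1R)-1-Ar-prop-2-yn-1-yl]-4-(4-methoxyfuran-2-yl)-3-oxobutanoate F5 (C1 set, C2 epimers that share one enolate; kept cold to avoid copper-mediated cyclisation onto the alkyne). Davis hydroxylation of the potassium enolate (KN(SiMe3)2, 2-(phenylsulfonyl)-3-phenyloxaziridine, THF, −78 °C), with the face chosen by allylic strain against the C1 substituents and the isomers separated at this stage, gives methyl (2S)-2-[(1R)-1-Ar-prop-2-yn-1-yl]-2-hydroxy-4-(4-methoxyfuran-2-yl)-3-oxobutanoate F6. Silylation (TBSOTf, 2,6-lutidine) returns to the route at 15.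

3. Step 14. The α-silyl radical may close 6-endo at C4, or take the doubly benzylic hydrogen from C1 by 1,5-transfer, which would scramble C1 and lose the tether. The fallback uses known olefination and dihydroxylation chemistry, and relies on steric shielding in place of the tether. It sets out from 18: Takai–Lombardo methylenation (Zn, CH2Br2, TiCl4, THF) of the enolisable, hindered ketone gives methyl (1S,2S)-7-(benzyloxy)-1-Ar-2-[(tert-butyldimethylsilyl)oxy]-6-methoxy-3-methylidene-1,2,3,4-tetrahydronaphthalene-2-carboxylate F7. Upjohn dihydroxylation (OsO4 cat., NMO, acetone/H2O) from the face away from the C2 silyl ether and the C1 aryl group should give methyl (1S,2S,3R)-7-(benzyloxy)-1-Ar-2-[(tert-butyldimethylsilyl)oxy]-3-hydroxy-3-(hydroxymethyl)-6-methoxy-1,2,3,4-tetrahydronaphthalene-2-carboxylate F8. HF·pyridine then returns to the route at 24.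

**Further compounds**

F1 | step 9 | methyl (2S)-2-[(1R)-1-Ar-prop-2-yn-1-yl]-2-[(tert-butyldimethylsilyl)oxy]-3-hydroxy-4-(4-methoxyfuran-2-yl)butanoate | C#C[C@H](c1cc(OCc2ccccc2)c(OCc2ccccc2)c(OC)c1)[C@@](O[Si](C)(C)C(C)(C)C)(C(=O)OC)C(O)Cc1cc(OC)co1
F2 | step 9 | methyl (1S,2S)-1-Ar-2-[(tert-butyldimethylsilyl)oxy]-3,7-dihydroxy-6-methoxy-1,2,3,4-tetrahydronaphthalene-2-carboxylate | COc1cc2c(cc1O)[C@H](c1cc(OCc3ccccc3)c(OCc3ccccc3)c(OC)c1)[C@@](O[Si](C)(C)C(C)(C)C)(C(=O)OC)C(O)C2
F3 | step 9 | methyl (1S,2S)-7-(benzyloxy)-1-Ar-2-[(tert-butyldimethylsilyl)oxy]-3-hydroxy-6-methoxy-1,2,3,4-tetrahydronaphthalene-2-carboxylate | COc1cc2c(cc1OCc3ccccc3)[C@H](c3cc(OCc4ccccc4)c(OCc4ccccc4)c(OC)c3)[C@@](O[Si](C)(C)C(C)(C)C)(C(=O)OC)C(O)C2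
F4 | step 8 | methyl 4-(4-methoxyfuran-2-yl)-3-oxobutanoate | COC(=O)CC(=O)Cc1cc(OC)co1
F5 | step 8 | methyl 2-[(1R)-1-Ar-prop-2-yn-1-yl]-4-(4-methoxyfuran-2-yl)-3-oxobutanoate | C#C[C@H](c1cc(OCc2ccccc2)c(OCc2ccccc2)c(OC)c1)C(C(=O)OC)C(=O)Cc1cc(OC)co1
F6 | step 8 | methyl (2S)-2-[(1R)-1-Ar-prop-2-yn-1-yl]-2-hydroxy-4-(4-methoxyfuran-2-yl)-3-oxobutanoate | C#C[C@H](c1cc(OCc2ccccc2)c(OCc2ccccc2)c(OC)c1)[C@@](O)(C(=O)OC)C(=O)Cc1cc(OC)co1
F7 | step 14 | methyl (1S,2S)-7-(benzyloxy)-1-Ar-2-[(tert-butyldimethylsilyl)oxy]-6-methoxy-3-methylidene-1,2,3,4-tetrahydronaphthalene-2-carboxylate | COc1cc2c(cc1OCc3ccccc3)[C@H](c3cc(OCc4ccccc4)c(OCc4ccccc4)c(OC)c3)[C@@](O[Si](C)(C)C(C)(C)C)(C(=O)OC)C(=C)C2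
F8 | step 14 | methyl (1S,2S,3R)-7-(benzyloxy)-1-Ar-2-[(tert-butyldimethylsilyl)oxy]-3-hydroxy-3-(hydroxymethyl)-6-methoxy-1,2,3,4-tetrahydronaphthalene-2-carboxylate | COc1cc2c(cc1OCc3ccccc3)[C@H](c3cc(OCc4ccccc4)c(OCc4ccccc4)c(OC)c3)[C@@](O[Si](C)(C)C(C)(C)C)(C(=O)OC)[C@](O)(CO)C2
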